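**Plan**

- Retrosynthetic cuts, in order:
  - the central aryl–CH2–aryl bridge, giving two identical filicinic–CH2–phloroglucinol halves and one formaldehyde carbon;
  - each filicinic–CH2–aryl bridge, giving an aminomethylated propionylfilicinic acid and propionylphloroglucinol;
  - in each end ring, the bond between the ring carbonyl carbon next to CMe2 and the ring carbon that carries the propanoyl group, opening the ring to a linear 2,2-dimethyl-3,5,7-triketo ester;
  - C3–C4 of that chain, giving hexane-2,4-dione and dimethyl 2,2-dimethylmalonate.
- Forward order: the chain is joined, the end ring is closed by a Claisen closure that copies the folding of a tetraketide in acylphloroglucinol biosynthesis, and then the outer and the central methylene bridges are made in turn. The aromatic rings are bought.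
- Enabling feature: the end ring is a 2-acyl-cyclohexane-1,3,5-trione. Its acyl-bearing ring carbon is a 1,3-diketone methylene in the open chain. Its quaternary CMe2 carbon has no proton, so the aldol and aromatisation paths of a polyketone are closed and only the Claisen path is left.
- Stereochemistry: none to set. The target has no stereocentre and no defined double-bond geometry.

Key step: step 2

Remark: every β-triketone unit is drawn as one enol tautomer, as in the target structure; the tautomers interconvert freely and count as one compound.

**Step 1**
Reactants: 1 hexane-2,4-dione; 2 dimethyl 2,2-dimethylmalonate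
Product: 4 methyl 2,2-dimethyl-3,5,7-trioxononanoate, via hexane-2,4-dione dilithium dianion 3 (not isolated)
Conditions: LiN(iPr)2 (3.1 equiv), THF, −78 → 0 °C; then 2 (1.3 equiv), −78 → 0 °C; cold 1 M HCl
Reagents that add atoms: none
Why: This is a Hauser–Harris acylation of a β-diketone 1,3-dianion, in which the second deprotonation should go to the terminal CH3 rather than the ethyl CH2, the terminal carbanion adds to one ester group of the non-enolisable diester, and the triketone formed is deprotonated at once by the third equivalent of base, which should stop a second addition.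

**Step 2**
Reactants: 4 methyl 2,2-dimethyl-3,5,7-trioxononanoate
Product: 5 3,5-dihydroxy-6,6-dimethyl-2-propanoylcyclohexa-2,4-dien-1-one (propionylfilicinic acid)
Conditions: KOtBu (2.5 equiv), THF, 0 → 50 °C; then 1 M HCl
Reagents that add atoms: none
Why: The base turns the 3,5,7-triketone into its enolate, the C6 carbon (the methylene between the C5 and C7 carbonyls) adds to the C1 ester carbonyl, methoxide leaves, and the product is deprotonated at once to the very stable β-triketone enolate, which should pull the equilibrium over. The closest known reaction type is the Claisen (Dieckmann-type) cyclisation of 3,5,7-triketo esters to acylphloroglucinols and of 3,5-diketo esters to cyclohexane-1,3,5-triones, the laboratory copy of the C6-to-C1 Claisen folding of a tetraketide by acylphloroglucinol synthases. The six-membered ring C1–C6 closes in the 6-exo-trig mode at the ester carbonyl, and as an enolate closure it is 6-(enolexo)-exo-trig through the C6=C7 enolate or 6-(enolendo)-exo-trig through the C5=C6 enolate, both allowed. No stereocentre is formed. The step needs C-acylation at C6 rather than an aldol closure or closure through oxygen, and the quaternary C2 with its two methyl groups secures this: it has no proton, so the C2-to-C7 aldol path to a resorcylate is closed, C6 is the only stabilised carbon nucleophile that can reach an electrophile through a six-membered transition state, and the gem-dialkyl effect favours the fold. The enol lactone that would arise from attack of the C5 enolate oxygen on C1 is an acyl enol ester, which alkoxide should reopen, so it drains into the same trione enolate.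

**Step 3**
Reactants: 5 propionylfilicinic acid
Product: 6 1-(2,6-dihydroxy-3,3-dimethyl-4-oxo-5-propanoylcyclohexa-1,5-dien-1-yl)-N,N-dimethylmethanaminium iodide
Conditions: Me2N=CH2 I (Eschenmoser's salt, 1.05 equiv), CH2Cl2, rt; trituration with Et2O
Reagents that add atoms: dimethylmethylideneammonium iodide (Eschenmoser's salt), C=[N+](C)C.[I-]
Why: This is a Mannich aminomethylation with a preformed iminium salt at the only nucleophilic ring CH of 5 (C4, between the two enol carbons), an addition in which every atom of both partners ends up in the ammonium salt, which should not eliminate until base is added.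

**Step 4**
Reactants: 6 the Mannich salt; 7 1-(2,4,6-trihydroxyphenyl)propan-1-one (propionylphloroglucinol, flopropione)
Product: 9 1-{2,4,6-trihydroxy-3-[(2,6-dihydroxy-3,3-dimethyl-4-oxo-5-propanoylcyclohexa-1,5-dien-1-yl)methyl]phenyl}propan-1-one, via methylidene trione 8 (not isolated)
Conditions: 7 (3 equiv), NaOAc (1.2 equiv), EtOH, 60 °C; dilute HCl work-up
Reagents that add atoms: none
Why: Base-triggered E1cB loss of dimethylamine should give the methylidene trione 8, a strong Michael acceptor of the quinone-methide kind, which the electron-rich ring carbon of 7 traps by conjugate (Friedel–Crafts-type) addition; the two free positions of 7 are equivalent and its excess should hold back a second alkylation.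

**Step 5**
Reactants: 9 (two molecules)
Product: 12 target CNP0541376.0, bis{2,4,6-trihydroxy-3-propanoyl-5-[(2,6-dihydroxy-3,3-dimethyl-4-oxo-5-propanoylcyclohexa-1,5-dien-1-yl)methyl]phenyl}methane, via hydroxymethyl adduct 10 (not isolated), via quinone methide 11 (not isolated)
Conditions: 37% aq. CH2O (0.5 equiv), KOH (3 equiv), H2O–MeOH, 0 °C, 10 min; then 1 M HCl
Reagents that add atoms: formaldehyde, C=O
Why: This is a base-mediated phenol–formaldehyde condensation (Lederer–Manasse hydroxymethylation, loss of hydroxide to the o-quinone methide, Michael addition of a second phenolate), and since 9 has a single free aromatic CH the reaction can only join two molecules and should not give oligomers.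

**Compound list**

1 | hexane-2,4-dione | CCC(=O)CC(C)=O | starting material
2 | dimethyl 2,2-dimethylmalonate | COC(=O)C(C)(C)C(=O)OC | starting material
3 | hexane-2,4-dione dilithium dianion (dilithium hexa-1,3-diene-2,4-diolate) | CCC(O[Li])=CC(=C)O[Li] | intermediate
4 | methyl 2,2-dimethyl-3,5,7-trioxononanoate | CCC(=O)CC(=O)CC(=O)C(C)(C)C(=O)OC | intermediate
5 | 3,5-dihydroxy-6,6-dimethyl-2-propanoylcyclohexa-2,4-dien-1-one (propionylfilicinic acid) | CCC(=O)C1=C(O)C=C(O)C(C)(C)C1=O | intermediate
6 | 1-(2,6-dihydroxy-3,3-dimethyl-4-oxo-5-propanoylcyclohexa-1,5-dien-1-yl)-N,N-dimethylmethanaminium iodide | CCC(=O)C1=C(O)C(C[NH+](C)C)=C(O)C(C)(C)C1=O.[I-] | intermediate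
7 | 1-(2,4,6-trihydroxyphenyl)propan-1-one (flopropione) | CCC(=O)c1c(O)cc(O)cc1O | starting material
8 | 5-hydroxy-2,2-dimethyl-6-methylidene-4-propanoylcyclohex-4-ene-1,3-dione (methylidene trione) | CCC(=O)C1=C(O)C(=C)C(=O)C(C)(C)C1=O | intermediate
9 | 1-{2,4,6-trihydroxy-3-[(2,6-dihydroxy-3,3-dimethyl-4-oxo-5-propanoylcyclohexa-1,5-dien-1-yl)methyl]phenyl}propan-1-one | CCC(=O)C1=C(O)C(Cc2c(O)cc(O)c(C(=O)CC)c2O)=C(O)C(C)(C)C1=O | intermediate
10 | 1-{2,4,6-trihydroxy-3-(hydroxymethyl)-5-[(2,6-dihydroxy-3,3-dimethyl-4-oxo-5-propanoylcyclohexa-1,5-dien-1-yl)methyl]phenyl}propan-1-one (hydroxymethyl adduct) | CCC(=O)C1=C(O)C(Cc2c(O)c(CO)c(O)c(C(=O)CC)c2O)=C(O)C(C)(C)C1=O | intermediate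
11 | 3,5-dihydroxy-6-methylidene-2-propanoyl-4-[(2,6-dihydroxy-3,3-dimethyl-4-oxo-5-propanoylcyclohexa-1,5-dien-1-yl)methyl]cyclohexa-2,4-dien-1-one (quinone methide) | CCC(=O)C1=C(O)C(CC2=C(O)C(=C)C(=O)C(C(=O)CC)=C2O)=C(O)C(C)(C)C1=O | intermediate
12 | CNP0541376.0, bis{2,4,6-trihydroxy-3-propanoyl-5-[(2,6-dihydroxy-3,3-dimethyl-4-oxo-5-propanoylcyclohexa-1,5-dien-1-yl)methyl]phenyl}methane | CCC(=O)C1=C(O)C(Cc2c(O)c(Cc3c(O)c(CC4=C(O)C(C)(C)C(=O)C(C(=O)CC)=C4O)c(O)c(C(=O)CC)c3O)c(O)c(C(=O)CC)c2O)=C(O)C(C)(C)C1=O | target

**Step count and risks**

Total steps: 5. Longest linear sequence: 5 steps (1 → 4 → 5 → 6 → 9 → 12); 7 enters at step 4.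

Steps most likely to fail:

Step 5. In aqueous alkali the methylene bridges between the filicinic and phloroglucinol rings can open by retro-Michael cleavage and recombine, so the bridges may be reshuffled. Fallback: a two-directional assembly that makes these bridges last and under buffered conditions. It sets out from 7 and 6. Condensation of 7 (fourfold excess) with aqueous formaldehyde in cold dilute NaOH should give the symmetric core 1,1'-[methanediylbis(2,4,6-trihydroxybenzene-3,1-diyl)]di(propan-1-one) F1, which has one free aromatic CH at each end. Both ends are then alkylated at the same time with 6 (2.2 equiv, NaOAc, EtOH, 60 °C) through the methylidene trione 8, and the route is rejoined at 12.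

Step 4. A second alkylation of the phloroglucinol ring may occur, and the methylidene trione may condense with itself (hetero-Diels–Alder dimerisation) instead of being trapped. Fallback: the bridge carbon is brought in at the aldehyde oxidation level, where the first substitution deactivates the ring against a second. It sets out from 7 and 5. Vilsmeier–Haack monoformylation of 7 (POCl3, DMF, then water) should give 2,4,6-trihydroxy-3-propanoylbenzaldehyde F2. A three-component reductive alkylation of 5 with F2 (L-proline cat., Hantzsch ester, CH2Cl2, rt; Knoevenagel condensation followed by transfer hydrogenation of the arylidene trione) then rejoins the route at 9.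

Step 2. Retro-Claisen cleavage at the C3 ketone next to the quaternary carbon, or closure through an enolate oxygen to a lactone or pyranone, may compete with the C-cyclisation. Fallback: the end ring is made by dearomatisation of an aromatic ring instead of by ring closure. It sets out from 7. Geminal C-dimethylation of 7 (MeI, NaOMe, MeOH, 0 °C → rt) at one free ring carbon should give the acylfilicinic acid directly and rejoins the route at 5. This fallback makes no new compound, F0.

**Further compounds**

F1 | step 5 | 1,1'-[methanediylbis(2,4,6-trihydroxybenzene-3,1-diyl)]di(propan-1-one) | CCC(=O)c1c(O)cc(O)c(Cc2c(O)cc(O)c(C(=O)CC)c2O)c1O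
F2 | step 4 | 2,4,6-trihydroxy-3-propanoylbenzaldehyde | CCC(=O)c1c(O)cc(O)c(C=O)c1O
F0 | step 2 | none | none
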